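A direct plan would build ring C first and ring A last: a simple 3-hydroxy-4-pyranone would be brominated, O-methylated and joined by Negishi coupling to a benzyl-protected ring B bromide to give the 2-aryl-3-methoxy-4-pyranone A1, four steps for a compound that holds little of the target's difficulty.
A1 would then be magnesiated next to its carbonyl group and added to a squaric diester (cyclobutenone A2), heated to the 5,8-dihydroxyflavone A3, methylated at the 8-OH and debenzylated.
Its weakest steps would be the following.
(a) The deprotonation of the pyranone C–H and its addition to the squaric ester: this metalation has no close precedent on a 4-pyranone, which is open to nucleophilic ring opening and whose C–H next to the ring oxygen is at least as acidic, so the bond that starts ring A would rest on an untested method.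
(b) The thermal ring opening and 6π closure that builds ring A: the closure onto the electron-poor pyranone C=C would have to beat attack of the hydroxyl group on the ketene, nothing in the substrate enforces it, and its product A3 is an air-sensitive hydroquinone.
(c) The methylation of one of the two hydroxyl groups of A3 with one equivalent of methylating agent: the selectivity would rest on a hydrogen bond alone and would be spent on the most precious material.

The retrosynthesis cuts ring C at O1–C2 and at C4–C4a. In ring A, C4a lies between the oxygen-bearing carbons C5 and C8a, and C6 and C8 carry the same group, so ring A without ring C is the mirror-symmetric 4,5,6-trimethoxyresorcinol: its only C–H is C4a and its two oxygens are interchangeable.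
In ring B, the 2'-oxygen and C4 are the ends of a six-atom chain (O2'–C2'–C1'–C2–C3–C4), so C2–C3–C4 can be stored on ring B as 3,4,7-trimethoxycoumarin: lactone carbonyl = C4, coumarin C4 = C2, ring oxygen = 2'-OH, 3-OMe in place.
Rings A and B are bought and a 2-pyranone is built on ring B. Ring C arises last: the C4a-lithiated ring A opens the 2-pyranone (C4–C4a), then a ring A oxygen closes the 4-pyranone (O1–C2) under base.
No pyranone is metalated, no squaric ester is used, and ring A arrives complete, so no hydroquinone and no selective methylation occur. The 5-OH and 2'-OH are set free, not told apart, and under base the ring B oxygen can add only reversibly, so the closure is not left to chance.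
Key step: step 6

Remark: the target is achiral; methyl 2-hydroxy-4-methoxybenzoate, methoxyacetyl chloride and 1,2,3-trimethoxybenzene are assumed to be commercial.

Step 1
Reactants: 1 methyl 2-hydroxy-4-methoxybenzoate; 2 methoxyacetyl chloride
Product: 3 methyl 4-methoxy-2-[(methoxyacetyl)oxy]benzoate
Conditions: 2 (1.2 equiv), Et3N (1.5 equiv), DMAP (5 mol %), CH2Cl2, 0 °C to rt
Reagents that add atoms: none
Why: O-acylation of the salicylate phenol by an acid chloride under nucleophilic catalysis (DMAP acyl transfer), which puts the future C3–C4 unit with its methoxy group on the future 2'-oxygen.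

Step 2
Reactants: 3 methyl 4-methoxy-2-[(methoxyacetyl)oxy]benzoate
Product: 5 4-hydroxy-3,7-dimethoxy-2H-chromen-2-one, via lithium coumarin-4-olate 4 (not isolated)
Conditions: LiN(SiMe3)2 (2.2 equiv), THF, −78 °C to rt; 1 M HCl
Reagents that add atoms: none
Why: Intramolecular Claisen (Dieckmann-type) condensation, the classical route from O-acylsalicylates to 4-hydroxycoumarins, in which the α-methoxy ester enolate attacks the neighbouring methyl ester (6-exo-trig) and deprotonation of the acidic product to 4 should pull the ester-exchange equilibria to one side.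

Step 3
Reactants: 5 4-hydroxy-3,7-dimethoxy-2H-chromen-2-one
Product: 6 3,4,7-trimethoxy-2H-chromen-2-one
Conditions: MeOH, conc. H2SO4 (cat.), reflux
Reagents that add atoms: methanol, CO
Why: Acid-catalysed (Fischer-type) etherification of a vinylogous carboxylic acid, the usual way from 4-hydroxycoumarins to 4-methoxycoumarins, which should give the 4-methyl ether only because the isomeric 2-methoxychromone is a ketene-acetal-like species that reverts under the same conditions.

Step 4
Reactants: 7 1,2,3-trimethoxybenzene
Product: 9 1,5-dibromo-2,3,4-trimethoxybenzene, via monobromide 8 (not isolated)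
Conditions: NBS (2.1 equiv), MeCN, 0 °C to rt, dark
Reagents that add atoms: N-bromosuccinimide, O=C1CCC(=O)N1Br
Why: Electrophilic aromatic bromination, in which each bromine should enter ortho to one outer methoxy group and para to the other (positions 4 and 6), the position para to the twisted central methoxy group being the least activated.

Step 5
Reactants: 9 1,5-dibromo-2,3,4-trimethoxybenzene
Product: 11 1,5-bis(benzyloxy)-2,3,4-trimethoxybenzene, via monobenzyl ether 10 (not isolated)
Conditions: BnOH (6 equiv), CuI (10 mol %), 3,4,7,8-tetramethyl-1,10-phenanthroline (20 mol %), Cs2CO3 (3 equiv), toluene, 110 °C, Ar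
Reagents that add atoms: benzyl alcohol, OCc1ccccc1
Why: Copper-catalysed Ullmann-type C–O coupling of aryl bromides with a primary alcohol, which should turn both bromides into benzyl ethers and so deliver the mirror-symmetric resorcinol diether without handling the air-sensitive free diol.

Step 6
Reactants: 11 1,5-bis(benzyloxy)-2,3,4-trimethoxybenzene; 6 3,4,7-trimethoxy-2H-chromen-2-one
Product: 15 (Z)-1-[2,6-bis(benzyloxy)-3,4,5-trimethoxyphenyl]-3-(2-hydroxy-4-methoxyphenyl)-2,3-dimethoxyprop-2-en-1-one, via aryllithium 12 (not isolated), via lithium hemiketal 13 (not isolated), via lithium phenoxide 14 (not isolated)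
Conditions: 11, n-BuLi (1.05 equiv), THF, 0 °C, 1 h; −78 °C, 6 (1.1 equiv) in THF, then to −20 °C; H2O, then pH 7 phosphate buffer; crude 15 used as such (no acidic silica)
Reagents that add atoms: none
Why: Directed ortho-lithiation takes the only ring proton of 11, which lies between the two benzyloxy groups (complex-induced proximity effect), and the hard aryllithium 12 adds 1,2 to the lactone carbonyl of 6, whose hemiketal alkoxide 13 collapses with loss of the ring B phenoxide to 14, so that one operation makes the C4–C4a bond, opens the 2-pyranone and frees the 2'-oxygen. The closest known reaction types are the addition of aryl Grignard and aryllithium reagents to the lactone carbonyl of 3-methoxycoumarins (the classical entry to flavylium salts) and the 1,2-addition of organolithiums to vinylogous esters (Stork–Danheiser). The step closes no ring but opens one; ring C is closed in step 7 by a 6-endo-trig oxa-Michael addition and β-elimination of methoxide. No stereocentre remains: the carbinol centre of 13 is lost on ring opening, and the Z double bond of 15, inherited from the coumarin, is of no consequence because the closure passes through an sp3 adduct. The step needs attack at the carbonyl carbon and not at the methoxy-bearing C4 of 6, and one addition only; the tetrasubstituted C4 shielded by the peri C5–H, the hard 2,6-disubstituted nucleophile and the hindered vinylogous-ester ketone that results should secure both. It also needs the ring B oxygen not to close back with loss of water, which is why 15 is kept away from acid: its cyclic hemiketal can go on to a 4-methoxybenzopyrylium ion only when protonated.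

Step 7
Reactants: 15 (Z)-1-[2,6-bis(benzyloxy)-3,4,5-trimethoxyphenyl]-3-(2-hydroxy-4-methoxyphenyl)-2,3-dimethoxyprop-2-en-1-one
Product: 18 5-hydroxy-2-(2-hydroxy-4-methoxyphenyl)-3,6,7,8-tetramethoxy-4H-chromen-4-one (5,2'-dihydroxy-3,6,7,8,4'-pentamethoxyflavone), via triol 16 (not isolated), via methoxyflavanone adduct 17 (not isolated)
Conditions: H2 (1 atm), Pd/C (10 wt %), NaHCO3 (0.2 equiv), EtOAc–MeOH, rt; filtered under Ar; K2CO3 (0.3 equiv), MeOH, 40 °C; aq. NaH2PO4
Reagents that add atoms: none
Why: Hydrogenolysis of the two aryl benzyl ethers followed by base-mediated oxa-Michael addition of a ring A phenoxide to the β-methoxy enone and E1cB loss of methanol (the standard chromone closure of 2-hydroxyaryl β-alkoxyvinyl ketones), in which either of the two equivalent ring A oxygens gives the same product, the other becomes the chelated 5-OH, the two transient stereocentres of 17 are lost, and the ring B phenoxide can add to the ketone only reversibly.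

Compound list
1 | methyl 2-hydroxy-4-methoxybenzoate | COC(=O)c1ccc(OC)cc1O | starting material
2 | methoxyacetyl chloride | COCC(=O)Cl | starting material
3 | methyl 4-methoxy-2-[(methoxyacetyl)oxy]benzoate | COCC(=O)Oc1cc(OC)ccc1C(=O)OC | intermediate
4 | lithium 3,7-dimethoxy-2-oxo-2H-chromen-4-olate | [Li+].COc1ccc2c([O-])c(OC)c(=O)oc2c1 | intermediate
5 | 4-hydroxy-3,7-dimethoxy-2H-chromen-2-one | COc1ccc2c(O)c(OC)c(=O)oc2c1 | intermediate
6 | 3,4,7-trimethoxy-2H-chromen-2-one | COc1ccc2c(OC)c(OC)c(=O)oc2c1 | intermediate
7 | 1,2,3-trimethoxybenzene | COc1cccc(OC)c1OC | starting material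
8 | 1-bromo-2,3,4-trimethoxybenzene | COc1ccc(Br)c(OC)c1OC | intermediate
9 | 1,5-dibromo-2,3,4-trimethoxybenzene | COc1c(Br)cc(Br)c(OC)c1OC | intermediate
10 | 1-(benzyloxy)-5-bromo-2,3,4-trimethoxybenzene | COc1c(Br)cc(OCc2ccccc2)c(OC)c1OC | intermediate
11 | 1,5-bis(benzyloxy)-2,3,4-trimethoxybenzene | COc1c(OCc2ccccc2)cc(OCc2ccccc2)c(OC)c1OC | intermediate
12 | [2,6-bis(benzyloxy)-3,4,5-trimethoxyphenyl]lithium | [Li]c1c(OCc2ccccc2)c(OC)c(OC)c(OC)c1OCc1ccccc1 | intermediate
13 | lithium 2-[2,6-bis(benzyloxy)-3,4,5-trimethoxyphenyl]-3,4,7-trimethoxy-2H-chromen-2-olate (racemic) | [Li]OC1(c2c(OCc3ccccc3)c(OC)c(OC)c(OC)c2OCc2ccccc2)Oc2cc(OC)ccc2C(OC)=C1OC | intermediate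
14 | lithium 2-{(Z)-3-[2,6-bis(benzyloxy)-3,4,5-trimethoxyphenyl]-1,2-dimethoxy-3-oxoprop-1-en-1-yl}-5-methoxyphenolate | [Li]Oc1cc(OC)ccc1/C(OC)=C(/OC)C(=O)c1c(OCc2ccccc2)c(OC)c(OC)c(OC)c1OCc1ccccc1 | intermediate
15 | (Z)-1-[2,6-bis(benzyloxy)-3,4,5-trimethoxyphenyl]-3-(2-hydroxy-4-methoxyphenyl)-2,3-dimethoxyprop-2-en-1-one (in equilibrium with its cyclic hemiketal, the protonated form of 13) | COc1ccc(/C(OC)=C(/OC)C(=O)c2c(OCc3ccccc3)c(OC)c(OC)c(OC)c2OCc2ccccc2)c(O)c1 | intermediate
16 | (Z)-1-(2,6-dihydroxy-3,4,5-trimethoxyphenyl)-3-(2-hydroxy-4-methoxyphenyl)-2,3-dimethoxyprop-2-en-1-one | COc1ccc(/C(OC)=C(/OC)C(=O)c2c(O)c(OC)c(OC)c(OC)c2O)c(O)c1 | intermediate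
17 | 5-hydroxy-2-(2-hydroxy-4-methoxyphenyl)-2,3,6,7,8-pentamethoxy-2,3-dihydro-4H-chromen-4-one (racemic mixture of diastereomers, both centres transient) | COc1ccc(C2(OC)Oc3c(OC)c(OC)c(OC)c(O)c3C(=O)C2OC)c(O)c1 | intermediate
18 | 5-hydroxy-2-(2-hydroxy-4-methoxyphenyl)-3,6,7,8-tetramethoxy-4H-chromen-4-one (5,2'-dihydroxy-3,6,7,8,4'-pentamethoxyflavone, achiral) | COc1ccc(-c2oc3c(OC)c(OC)c(OC)c(O)c3c(=O)c2OC)c(O)c1 | target

Total step count: 7. Longest linear sequence: 5 steps (steps 1, 2, 3, 6, 7); the ring A branch (steps 4, 5) joins at step 6.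

Steps most likely to fail

Step 6. The aryllithium may attack the methoxy-bearing C4 of the lactone (addition–elimination) instead of the carbonyl group, or the freed ring B oxygen may close back onto the new ketone with loss of water during isolation. The fallback does the acyl transfer on an open-chain Weinreb amide whose ring B oxygen is capped, and never exposes the free ring B phenol beside the ketone. It sets out from 6:
- Ring opening with Me2AlN(OMe)Me (from AlMe3 and MeNHOMe·HCl, CH2Cl2, 0 °C to rt) should give (Z)-3-(2-hydroxy-4-methoxyphenyl)-N,2,3-trimethoxy-N-methylprop-2-enamide F1.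
- F1 would be silylated at once (TBSCl, imidazole, DMF) to (Z)-3-{2-[(tert-butyldimethylsilyl)oxy]-4-methoxyphenyl}-N,2,3-trimethoxy-N-methylprop-2-enamide F2.
- Aryllithium 12, made from 11 as in step 6, would add to F2 at −78 °C. The chelated tetrahedral intermediate of the Weinreb ketone synthesis should allow one addition only and give (Z)-1-[2,6-bis(benzyloxy)-3,4,5-trimethoxyphenyl]-3-{2-[(tert-butyldimethylsilyl)oxy]-4-methoxyphenyl}-2,3-dimethoxyprop-2-en-1-one F3.
- Hydrogenolysis (H2, Pd/C, EtOAc–MeOH) should give (Z)-3-{2-[(tert-butyldimethylsilyl)oxy]-4-methoxyphenyl}-1-(2,6-dihydroxy-3,4,5-trimethoxyphenyl)-2,3-dimethoxyprop-2-en-1-one F4.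
- K2CO3 in MeOH would then close ring C and cleave the aryl silyl ether, through 2-{2-[(tert-butyldimethylsilyl)oxy]-4-methoxyphenyl}-5-hydroxy-3,6,7,8-tetramethoxy-4H-chromen-4-one F5 or through triol 16, so that the fallback comes back to the route at 18.

Step 5. Oxidative addition at the second, electron-rich and ortho-substituted C–Br bond may be slow, and reduction of C–Br to C–H may compete, so that the double etherification stalls. The fallback sets out from 9 and makes the C–O bonds as phenols first. A palladium-catalysed hydroxylation (Pd2(dba)3, tBuXPhos, KOH, dioxane–H2O, 100 °C, degassed) should give 4,5,6-trimethoxybenzene-1,3-diol F6. A Williamson benzylation (BnBr, K2CO3, DMF, rt, Ar) would bring it back to the route at 11.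

Step 2. The aryl ester enolate may fragment to methoxyketene and phenoxide (E1cB) faster than it attacks the deactivated benzoate, and the ketene may be lost by oligomerisation. The fallback forms the C–C bond with no aryl ester present and sets out from 1:
- Protection (MOMCl, iPr2NEt, CH2Cl2) should give methyl 4-methoxy-2-(methoxymethoxy)benzoate F7.
- A crossed Claisen condensation with the lithium enolate of methyl methoxyacetate (LDA, THF, −78 °C, 2.2 equiv) should give methyl 2-methoxy-3-[4-methoxy-2-(methoxymethoxy)phenyl]-3-oxopropanoate F8.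
- HCl in MeOH at 50 °C would remove the acetal and lactonise the freed phenol onto the methyl ester, returning to the route at 5.

Further compounds
F1 | step 6 | (Z)-3-(2-hydroxy-4-methoxyphenyl)-N,2,3-trimethoxy-N-methylprop-2-enamide | COc1ccc(/C(OC)=C(/OC)C(=O)N(C)OC)c(O)c1
F2 | step 6 | (Z)-3-{2-[(tert-butyldimethylsilyl)oxy]-4-methoxyphenyl}-N,2,3-trimethoxy-N-methylprop-2-enamide | COc1ccc(/C(OC)=C(/OC)C(=O)N(C)OC)c(O[Si](C)(C)C(C)(C)C)c1
F3 | step 6 | (Z)-1-[2,6-bis(benzyloxy)-3,4,5-trimethoxyphenyl]-3-{2-[(tert-butyldimethylsilyl)oxy]-4-methoxyphenyl}-2,3-dimethoxyprop-2-en-1-one | COc1ccc(/C(OC)=C(/OC)C(=O)c2c(OCc3ccccc3)c(OC)c(OC)c(OC)c2OCc2ccccc2)c(O[Si](C)(C)C(C)(C)C)c1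
F4 | step 6 | (Z)-3-{2-[(tert-butyldimethylsilyl)oxy]-4-methoxyphenyl}-1-(2,6-dihydroxy-3,4,5-trimethoxyphenyl)-2,3-dimethoxyprop-2-en-1-one | COc1ccc(/C(OC)=C(/OC)C(=O)c2c(O)c(OC)c(OC)c(OC)c2O)c(O[Si](C)(C)C(C)(C)C)c1
F5 | step 6 | 2-{2-[(tert-butyldimethylsilyl)oxy]-4-methoxyphenyl}-5-hydroxy-3,6,7,8-tetramethoxy-4H-chromen-4-one | COc1ccc(-c2oc3c(OC)c(OC)c(OC)c(O)c3c(=O)c2OC)c(O[Si](C)(C)C(C)(C)C)c1
F6 | step 5 | 4,5,6-trimethoxybenzene-1,3-diol | COc1c(O)cc(O)c(OC)c1OC
F7 | step 2 | methyl 4-methoxy-2-(methoxymethoxy)benzoate | COCOc1cc(OC)ccc1C(=O)OC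
F8 | step 2 | methyl 2-methoxy-3-[4-methoxy-2-(methoxymethoxy)phenyl]-3-oxopropanoate (racemic) | COCOc1cc(OC)ccc1C(=O)C(OC)C(=O)OC
A1 | direct plan | 2-[2-(benzyloxy)-4-methoxyphenyl]-3-methoxy-4H-pyran-4-one | COc1ccc(-c2occc(=O)c2OC)c(OCc2ccccc2)c1
A2 | direct plan | 4-{6-[2-(benzyloxy)-4-methoxyphenyl]-5-methoxy-4-oxo-4H-pyran-3-yl}-4-hydroxy-2,3-dimethoxycyclobut-2-en-1-one (racemic) | COC1=C(OC)C(O)(c2coc(-c3ccc(OC)cc3OCc3ccccc3)c(OC)c2=O)C1=O
A3 | direct plan | 2-[2-(benzyloxy)-4-methoxyphenyl]-5,8-dihydroxy-3,6,7-trimethoxy-4H-chromen-4-one | COc1ccc(-c2oc3c(O)c(OC)c(OC)c(O)c3c(=O)c2OC)c(OCc2ccccc2)c1
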